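**Retrosynthetic overview**
- The target comes from its C3 PMB ether by DDQ. The two angelates go on last, onto a C5,C9-diol. The (R)-2-methylbutanoate is carried through from the open-chain stage.
- Key disconnection: the C7–C8 and C8–O bonds. An open-chain C8 methyl ketone carrying a C7 (dimethylamino)oxosulfonium ylide closes the ten-membered carbocycle first (as a betaine) and the oxirane second, in the same flask.
- Open-chain precursor: C9–C10 by a catalyst-controlled syn-aldol of silyloxyacetone; C5 by CBS reduction; C6–C7–S by vinyl addition followed by thia-Michael addition.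
- C10–C1–C2–C3–C4–C5 comes from (S)-carvone: trans epoxidation, epoxide alcoholysis with inversion at C3, then cleavage of the six-membered ring between C5 and C10.

Assumption: the target is made exactly as drawn (angelate = (Z)-2-methylbut-2-enoate; (R)-2-methylbutanoate). Locants C1–C10 are the ring carbons in the order of the target SMILES (C1 isopropenyl-bearing, C10 2-methylbutanoate-bearing; 1R,3R,4S,5S,7S,8S,9S,10R). PMB = 4-methoxybenzyl, TES = triethylsilyl, TBS = tert-butyldimethylsilyl.

**Route**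

Step 1
Reactants: 1 (S)-(+)-carvone
Product: 2 trans-carvone oxide, (1S,4S,6S)-1-methyl-4-(prop-1-en-2-yl)-7-oxabicyclo[4.1.0]heptan-2-one
Conditions: 30% aq H2O2, NaOH (cat.), MeOH, 0 °C
Reagents that add atoms: hydrogen peroxide, OO
Why: Weitz–Scheffer nucleophilic epoxidation, in which hydroperoxide adds to the enone β-carbon anti to the pseudo-equatorial isopropenyl group, so the oxirane forms trans to it as one diastereomer, fixing the C4 oxygen and preparing C3 for inversion.

Step 2
Reactants: 2 trans-carvone oxide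
Product: 3 (2S,3R,5S)-2-hydroxy-3-(4-methoxybenzyloxy)-2-methyl-5-(prop-1-en-2-yl)cyclohexan-1-one
Conditions: 4-methoxybenzyl alcohol (3 equiv), Cu(BF4)2·6H2O (5 mol%), CH2Cl2, rt
Reagents that add atoms: 4-methoxybenzyl alcohol, COc1ccc(CO)cc1
Why: Lewis-acid-catalysed epoxide alcoholysis, with SN2 attack at C3 (remote from the carbonyl; the α-carbon is tertiary and deactivated, as in the known LiCl/TFA opening of this epoxide), which inverts C3 to the target 3R configuration and leaves C4 untouched.

Step 3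
Reactants: 3 PMB ether α-ketol
Product: 4 C4 O-TES ether of 3, (2S,3R,5S)-3-(4-methoxybenzyloxy)-2-methyl-5-(prop-1-en-2-yl)-2-(triethylsilyloxy)cyclohexan-1-one
Conditions: Et3SiOTf, 2,6-lutidine, CH2Cl2, −78 to 0 °C
Reagents that add atoms: triethylsilyl trifluoromethanesulfonate, CC[Si](CC)(CC)OS(=O)(=O)C(F)(F)F
Why: Silylation of the tertiary α-ketol with the silyl triflate masks C4–OH so that the later glycol cleavage can only take place between C5 and C10; no stereocentre changes.

Step 4
Reactants: 4 silyl ether ketone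
Product: 5 α'-hydroxy ketone (4 with OH on the ring CH2 next to the carbonyl, the future C10; both epimers)
Conditions: KN(SiMe3)2, THF, −78 °C; trans-2-(phenylsulfonyl)-3-phenyloxaziridine; AcOH quench
Reagents that add atoms: trans-2-(phenylsulfonyl)-3-phenyloxaziridine, O=S(=O)(c1ccccc1)N1OC1c1ccccc1
Why: Davis enolate hydroxylation, where the ketone can enolise only toward the ring CH2 and the new carbinol centre becomes the C10 aldehyde in step 6, so its configuration does not matter.

Step 5
Reactants: 5 α'-hydroxy ketone; 6 vinylmagnesium bromide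
Product: 7 vinyl diol (tertiary vinyl carbinol at C5, secondary alcohol at C10; both new centres as mixtures)
Conditions: CH2=CHMgBr (3 equiv), THF, −78 to 0 °C; H2O quench
Reagents that add atoms: none
Why: Grignard 1,2-addition to the magnesium alkoxide of the ketol brings in C6 and C7, and the new carbinol carbon becomes the C5 ketone in step 6, so its configuration does not matter.

Step 6
Reactants: 7 vinyl diol
Product: 9 keto aldehyde sulfide (C10 aldehyde; C5 ketone bearing CH2CH2SPh), via enone aldehyde 8 (not isolated)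
Conditions: Pb(OAc)4, CH2Cl2, −20 °C; filter through K2CO3/Celite; then PhSH (1.1 equiv), Et3N (10 mol%), 0 °C
Reagents that add atoms: thiophenol, Sc1ccccc1
Why: Criegee glycol cleavage opens the six-membered ring between C5 and C10 to a vinyl ketone and an aldehyde, and thia-Michael addition traps the polymerisable enone at once and places sulfur on C7; no stereocentre is formed.

Step 7
Reactants: 9 keto aldehyde sulfide
Product: 10 (5S)-diol sulfide (C5 secondary alcohol; C10 primary alcohol)
Conditions: (R)-2-methyl-CBS-oxazaborolidine (0.5 equiv), catecholborane (4 equiv), toluene, −78 to −30 °C; aq NaOH work-up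
Reagents that add atoms: none
Why: Corey–Bakshi–Shibata reduction with the quaternary C4 as the large group gives 5S, the sense also favoured by Felkin–Anh attack anti to the C4–OSi bond; the aldehyde is reduced in the same pot and catecholborane spares the isopropenyl group.

Step 8
Reactants: 10 diol sulfide
Product: 11 NH-sulfoximine diol (both sulfur epimers)
Conditions: PhI(OAc)2 (2.5 equiv), NH2CO2NH4 (2 equiv), MeOH, rt
Reagents that add atoms: ammonium carbamate, NC(=O)[O-].[NH4+]; (diacetoxyiodo)benzene, CC(=O)OI(OC(C)=O)c1ccccc1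
Why: One-pot NH and O transfer to a sulfide (iodonitrene, sulfilimine, then sulfanenitrile) tolerates alcohols and the alkene; sulfur becomes a stereocentre as a mixture, which is irrelevant because sulfur is expelled in step 15.

Step 9
Reactants: 11 NH-sulfoximine diol
Product: 12 N-methylsulfoximine diol
Conditions: Me3OBF4 (1.2 equiv), CH2Cl2, 0 °C; then aq NaHCO3
Reagents that add atoms: trimethyloxonium tetrafluoroborate, C[O+](C)C.F[B-](F)(F)F
Why: N-alkylation of the sulfoximine nitrogen with Meerwein's salt followed by basic work-up (Johnson's protocol) methylates nitrogen only, since the alcohols are not alkylated without base; no stereocentre changes.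

Step 10
Reactants: 12 N-methylsulfoximine diol
Product: 13 bis-TES ether (C5 O-TES; C10 CH2O-TES)
Conditions: Et3SiOTf (2.5 equiv), 2,6-lutidine, CH2Cl2, −78 °C
Reagents that add atoms: triethylsilyl trifluoromethanesulfonate (first equivalent), CC[Si](CC)(CC)OS(=O)(=O)C(F)(F)F; triethylsilyl trifluoromethanesulfonate (second equivalent), CC[Si](CC)(CC)OS(=O)(=O)C(F)(F)F
Why: Exhaustive silylation builds in two equivalents of the silyl triflate, one on each hydroxyl, which protects C5–OH for the ylide step and turns the primary alcohol into the ether that is oxidised directly in step 11; no stereocentre changes.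

Step 11
Reactants: 13 bis-TES ether
Product: 14 C10 aldehyde (C5 O-TES kept)
Conditions: (COCl)2, DMSO, CH2Cl2, −78 to −40 °C; then Et3N, −78 °C
Reagents that add atoms: none
Why: Swern oxidation of a primary triethylsilyl ether, in which chlorodimethylsulfonium chloride cleaves only the unhindered primary Si–O bond and oxidises it to the aldehyde while secondary and tertiary silyl ethers survive; C1 is preserved by low temperature and immediate use.

Step 12
Reactants: 14 C10 aldehyde; 15 1-(tert-butyldimethylsilyloxy)propan-2-one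
Product: 16 syn-aldol (C8 methyl ketone; 9S O-TBS; 10R OH)
Conditions: O-tert-butyl-D-threonine (20 mol%), 5-methyl-1H-tetrazole (10 mol%), NMP, 4 °C
Reagents that add atoms: none
Why: Direct syn-selective enamine aldol under primary-amino-acid catalysis, where the Z-enamine of the silyloxyacetone (held by an N–H···O hydrogen bond) adds under catalyst control and the D-catalyst gives the 9S,10R syn-diol pattern.

Step 13
Reactants: 16 syn-aldol; 17 (R)-2-methylbutanoic acid
Product: 18 C10 (R)-2-methylbutanoate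
Conditions: DCC, DMAP (10 mol%), CH2Cl2, 0 °C to rt
Reagents that add atoms: none
Why: Steglich esterification of the only free hydroxyl (C10) with retention at every stereocentre, kept cold and with little DMAP to avoid β-elimination and racemisation of the acid.

Step 14
Reactants: 18 sulfoximine keto ester
Product: 19 (dimethylamino)oxosulfonium tetrafluoroborate
Conditions: Me3OBF4 (1.5 equiv), 2,6-di-tert-butyl-4-methylpyridine (0.2 equiv), CH2Cl2, rt
Reagents that add atoms: trimethyloxonium tetrafluoroborate, C[O+](C)C.F[B-](F)(F)F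
Why: A second N-methylation with Meerwein's salt gives Johnson's aminooxosulfonium salt, whose only α-hydrogens are on C7 and are about ten pKa units more acidic than the ketone α-hydrogens.

Step 15
Reactants: 19 (dimethylamino)oxosulfonium tetrafluoroborate
Product: 22 protected 7S,8S-epoxycyclodecane (ten-membered carbocycle fused to the oxirane), via sulfoxonium ylide 20 (not isolated), via alkoxide betaine 21 (not isolated)
Conditions: LiN(SiMe3)2 (1.0 equiv), THF, −78 °C; dilute to 2 mM, −78 °C to rt, 24 h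
Reagents that add atoms: none
Why: Proposed new method: intramolecular Johnson alkylidene transfer, the closest precedent being intermolecular epoxidation of ketones by (dimethylamino)alkylphenyloxosulfonium ylides (Johnson–Corey–Chaykovsky reaction); the salt (pKa about 15 in DMSO) is deprotonated selectively, the stabilised ylide adds reversibly to the C8 methyl ketone so the chain can find a productive ten-membered betaine, and irreversible 3-exo-tet displacement of N,N-dimethylbenzenesulfinamide with inversion at C7 closes the oxirane, so carbocycle and epoxide form in one operation; a cis-fused oxirane (C6 and C9 cis) is expected from the less strained cis-cyclodecene-like closure, and of the two cis isomers the 7S,8S one has the oxirane oxygen on the ring periphery trans to the pseudo-equatorial C9 silyloxy group (the arrangement peracids give with 8- and 9-membered cycloalk-2-enols), which is the basis, and the least secure point of the route, for the C7/C8 outcome.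

Step 16
Reactants: 22 protected macrocyclic epoxide
Product: 23 triol (C4, C5 and C9 OH free; C3 O-PMB; C10 ester)
Conditions: HF·pyridine, pyridine, THF, 0 °C to rt
Reagents that add atoms: none
Why: Buffered fluoride desilylation removes the two TES groups and the TBS group without base, which avoids Payne rearrangement of the C9 alkoxide and acyl migration; no stereocentre changes.

Step 17
Reactants: 23 triol; 24 angelic acid
Product: 25 C5,C9-bis-angelate (C3 PMB ether of the target)
Conditions: angelic acid (4 equiv), 2,4,6-trichlorobenzoyl chloride (4 equiv), Et3N, toluene, rt; then 23, 75 °C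
Reagents that add atoms: angelic acid (the second equivalent of 24 that is built in), C/C=C(/C)C(=O)O
Why: Yamaguchi mixed-anhydride esterification without DMAP (the usual way to put on angelates without Z-to-E isomerisation) builds in two equivalents of angelic acid, one on each of the secondary C5 and C9 alcohols, while the tertiary C4–OH stays free.

Step 18
Reactants: 25 C3 PMB ether of the target
Product: 26 target CNP0246823.2
Conditions: DDQ, CH2Cl2/pH 7 phosphate buffer, 0 °C
Reagents that add atoms: none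
Why: Oxidative PMB cleavage with DDQ frees C3–OH under neutral conditions that spare the epoxide, the three esters and the alkenes, and it comes last because free C3–OH could open the oxirane transannularly under acid or base.

**Compound list**
1 | (S)-(+)-carvone | C=C(C)[C@H]1CC=C(C)C(=O)C1 | starting material
2 | trans-carvone oxide, (1S,4S,6S)-1-methyl-4-(prop-1-en-2-yl)-7-oxabicyclo[4.1.0]heptan-2-one | C=C(C)[C@H]1C[C@@H]2O[C@]2(C)C(=O)C1 | intermediate
3 | (2S,3R,5S)-2-hydroxy-3-(4-methoxybenzyloxy)-2-methyl-5-(prop-1-en-2-yl)cyclohexan-1-one | C=C(C)[C@H]1C[C@@H](OCc2ccc(OC)cc2)[C@](C)(O)C(=O)C1 | intermediate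
4 | (2S,3R,5S)-3-(4-methoxybenzyloxy)-2-methyl-5-(prop-1-en-2-yl)-2-(triethylsilyloxy)cyclohexan-1-one | C=C(C)[C@H]1C[C@@H](OCc2ccc(OC)cc2)[C@](C)(O[Si](CC)(CC)CC)C(=O)C1 | intermediate
5 | 6-hydroxy derivative of 4 (OH on the ring CH2 next to C=O; both epimers) | C=C(C)[C@H]1C[C@@H](OCc2ccc(OC)cc2)[C@](C)(O[Si](CC)(CC)CC)C(=O)C1O | intermediate
6 | vinylmagnesium bromide | C=C[Mg]Br | starting material
7 | 1-vinylcyclohexane-1,2-diol from 5 (vinyl on the former carbonyl carbon; both carbinol centres as mixtures) | C=C(C)[C@H]1C[C@@H](OCc2ccc(OC)cc2)[C@](C)(O[Si](CC)(CC)CC)C(O)(C=C)C1O | intermediate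
8 | open-chain enone aldehyde: C10 aldehyde, C1 isopropenyl, C3 O-PMB, C4 methyl and O-TES, C5 vinyl ketone (C1, C3, C4 as in the target) | C=C(C)[C@H](C=O)C[C@@H](OCc1ccc(OC)cc1)[C@](C)(O[Si](CC)(CC)CC)C(=O)C=C | intermediate
9 | keto aldehyde sulfide: as 8 with the C5 ketone bearing CH2CH2SPh | C=C(C)[C@H](C=O)C[C@@H](OCc1ccc(OC)cc1)[C@](C)(O[Si](CC)(CC)CC)C(=O)CCSc1ccccc1 | intermediate
10 | (5S)-diol sulfide: C10 CH2OH, C5 secondary OH, C7 SPh | C=C(C)[C@H](CO)C[C@@H](OCc1ccc(OC)cc1)[C@](C)(O[Si](CC)(CC)CC)[C@@H](O)CCSc1ccccc1 | intermediate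
11 | NH-sulfoximine of 10 (S-phenyl, C7 on sulfur; sulfur epimers) | C=C(C)[C@H](CO)C[C@@H](OCc1ccc(OC)cc1)[C@](C)(O[Si](CC)(CC)CC)[C@@H](O)CCS(=N)(=O)c1ccccc1 | intermediate
12 | N-methylsulfoximine diol | C=C(C)[C@H](CO)C[C@@H](OCc1ccc(OC)cc1)[C@](C)(O[Si](CC)(CC)CC)[C@@H](O)CCS(=O)(=NC)c1ccccc1 | intermediate
13 | bis-TES ether of 12 (C5 O-TES and C10 CH2O-TES) | C=C(C)[C@H](CO[Si](CC)(CC)CC)C[C@@H](OCc1ccc(OC)cc1)[C@](C)(O[Si](CC)(CC)CC)[C@@H](O[Si](CC)(CC)CC)CCS(=O)(=NC)c1ccccc1 | intermediate
14 | C10 aldehyde (C3 O-PMB, C4 O-TES, C5 O-TES, C7 N-methylsulfoximine) | C=C(C)[C@H](C=O)C[C@@H](OCc1ccc(OC)cc1)[C@](C)(O[Si](CC)(CC)CC)[C@@H](O[Si](CC)(CC)CC)CCS(=O)(=NC)c1ccccc1 | intermediate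
15 | 1-(tert-butyldimethylsilyloxy)propan-2-one | CC(=O)CO[Si](C)(C)C(C)(C)C | starting material
16 | syn-aldol: C8 methyl ketone, (9S) O-TBS, (10R) OH | C=C(C)[C@H]([C@@H](O)[C@H](O[Si](C)(C)C(C)(C)C)C(C)=O)C[C@@H](OCc1ccc(OC)cc1)[C@](C)(O[Si](CC)(CC)CC)[C@@H](O[Si](CC)(CC)CC)CCS(=O)(=NC)c1ccccc1 | intermediate
17 | (R)-2-methylbutanoic acid | CC[C@@H](C)C(=O)O | starting material
18 | C10 (R)-2-methylbutanoate of 16 | C=C(C)[C@H]([C@@H](OC(=O)[C@H](C)CC)[C@H](O[Si](C)(C)C(C)(C)C)C(C)=O)C[C@@H](OCc1ccc(OC)cc1)[C@](C)(O[Si](CC)(CC)CC)[C@@H](O[Si](CC)(CC)CC)CCS(=O)(=NC)c1ccccc1 | intermediate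
19 | (dimethylamino)phenyloxosulfonium tetrafluoroborate (sulfur on C7) | C=C(C)[C@H]([C@@H](OC(=O)[C@H](C)CC)[C@H](O[Si](C)(C)C(C)(C)C)C(C)=O)C[C@@H](OCc1ccc(OC)cc1)[C@](C)(O[Si](CC)(CC)CC)[C@@H](O[Si](CC)(CC)CC)CC[S+](=O)(N(C)C)c1ccccc1.F[B-](F)(F)F | intermediate
20 | C7 sulfoxonium ylide from 19 | C=C(C)[C@H]([C@@H](OC(=O)[C@H](C)CC)[C@H](O[Si](C)(C)C(C)(C)C)C(C)=O)C[C@@H](OCc1ccc(OC)cc1)[C@](C)(O[Si](CC)(CC)CC)[C@@H](O[Si](CC)(CC)CC)C[CH-][S+](=O)(N(C)C)c1ccccc1 | intermediate
21 | ten-membered betaine: C8 alkoxide, C7 sulfoxonium | C=C(C)[C@H]1C[C@@H](OCc3ccc(OC)cc3)[C@](C)(O[Si](CC)(CC)CC)[C@@H](O[Si](CC)(CC)CC)C[C@@H]([S+](=O)(N(C)C)c2ccccc2)[C@@]([O-])(C)[C@@H](O[Si](C)(C)C(C)(C)C)[C@@H]1OC(=O)[C@H](C)CC | intermediate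
22 | protected macrocyclic epoxide: C3 O-PMB, C4 O-TES, C5 O-TES, 7S,8S epoxide, C9 O-TBS, C10 (R)-2-methylbutanoate (ring centres as in the target) | C=C(C)[C@H]1C[C@@H](OCc3ccc(OC)cc3)[C@](C)(O[Si](CC)(CC)CC)[C@@H](O[Si](CC)(CC)CC)C[C@@H]2O[C@]2(C)[C@@H](O[Si](C)(C)C(C)(C)C)[C@@H]1OC(=O)[C@H](C)CC | intermediate
23 | triol: C4, C5, C9 OH; C3 O-PMB; C10 (R)-2-methylbutanoate | C=C(C)[C@H]1C[C@@H](OCc3ccc(OC)cc3)[C@](C)(O)[C@@H](O)C[C@@H]2O[C@]2(C)[C@@H](O)[C@@H]1OC(=O)[C@H](C)CC | intermediate
24 | angelic acid, (Z)-2-methylbut-2-enoic acid | C/C=C(/C)C(=O)O | starting material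
25 | C3 PMB ether of the target (C5 and C9 angelates) | C=C(C)[C@H]1C[C@@H](OCc3ccc(OC)cc3)[C@](C)(O)[C@@H](OC(=O)/C(C)=C\C)C[C@@H]2O[C@]2(C)[C@@H](OC(=O)/C(C)=C\C)[C@@H]1OC(=O)[C@H](C)CC | intermediate
26 | CNP0246823.2 | C=C(C)[C@H]1C[C@@H](O)[C@](C)(O)[C@@H](OC(=O)/C(C)=C\C)C[C@@H]2O[C@]2(C)[C@@H](OC(=O)/C(C)=C\C)[C@@H]1OC(=O)[C@H](C)CC | target

**Totals and risks**
Total step count: 18. Longest linear sequence: 18 steps (1 to 26); compounds 6, 15, 17 and 24 are bought.

Most likely to fail:

1. Step 15 (ring closure and C7/C8 facial selectivity are unprecedented at this ring size). The fallback sets out from 19 and returns at 22. NaI in acetone displaces the sulfinamide from C7 to give the primary iodide F1. PPh3 in MeCN at 80 °C gives the phosphonium iodide F2. KN(SiMe3)2 in toluene at high dilution forms the phosphorane, which closes the ring by intramolecular Wittig reaction with the C8 ketone to the (Z)-cyclodecene F3. One equivalent of mCPBA with NaHCO3 at −20 °C then epoxidises the trisubstituted ring alkene (faster than the isopropenyl group) from the periphery, anti to the C9 silyloxy group, to give 22.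

2. Step 12 (possible C1 epimerisation through the enamine, uncertain regioselectivity and matched/mismatched behaviour of the silyloxyacetone). The fallback sets out from 14 and returns at 16. (S)-4-Benzyloxazolidin-2-one is N-acylated (n-BuLi, then TBSOCH2COCl) to the glycolyl imide F4. Its dibutylboron Z-enolate (Bu2BOTf, Et3N, −78 °C) adds to 14 under auxiliary control to give the Evans syn-aldol imide F5. MeNH(OMe)·HCl with AlMe3 gives the Weinreb amide F6, and CH3MgBr at −78 to 0 °C gives 16.

3. Step 17 (two hindered secondary alcohols, each next to a fully substituted carbon; angelate can isomerise to tiglate). The fallback sets out from 23 and returns at 25. DCC/DMAP esterification with 2-[bis(2,2,2-trifluoroethoxy)phosphoryl]propanoic acid gives the bis(phosphonopropanoate) F7. Still–Gennari olefination (KN(SiMe3)2, 18-crown-6, THF, −78 °C, acetaldehyde) then builds both Z-2-methylbut-2-enoates on the molecule to give 25.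

**Further compounds**
F1 | step 15 | C7 primary iodide (19 with iodide in place of the sulfoxonium group) | C=C(C)[C@H]([C@@H](OC(=O)[C@H](C)CC)[C@H](O[Si](C)(C)C(C)(C)C)C(C)=O)C[C@@H](OCc1ccc(OC)cc1)[C@](C)(O[Si](CC)(CC)CC)[C@@H](O[Si](CC)(CC)CC)CCI
F2 | step 15 | C7 triphenylphosphonium iodide | C=C(C)[C@H]([C@@H](OC(=O)[C@H](C)CC)[C@H](O[Si](C)(C)C(C)(C)C)C(C)=O)C[C@@H](OCc1ccc(OC)cc1)[C@](C)(O[Si](CC)(CC)CC)[C@@H](O[Si](CC)(CC)CC)CC[P+](c1ccccc1)(c1ccccc1)c1ccccc1.[I-]
F3 | step 15 | protected (Z)-cyclodec-7-ene (C7=C8, methyl on C8) | C=C(C)[C@H]1C[C@@H](OCc3ccc(OC)cc3)[C@](C)(O[Si](CC)(CC)CC)[C@@H](O[Si](CC)(CC)CC)C/C=C(C)\[C@@H](O[Si](C)(C)C(C)(C)C)[C@@H]1OC(=O)[C@H](C)CC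
F4 | step 12 | (S)-4-benzyl-3-[(tert-butyldimethylsilyloxy)acetyl]oxazolidin-2-one | CC(C)(C)[Si](C)(C)OCC(=O)N1C(=O)OC[C@@H]1Cc1ccccc1
F5 | step 12 | Evans syn-aldol imide (C8 acyl oxazolidinone; 9S O-TBS; 10R OH) | C=C(C)[C@H]([C@@H](O)[C@H](O[Si](C)(C)C(C)(C)C)C(=O)N1C(=O)OC[C@@H]1Cc1ccccc1)C[C@@H](OCc1ccc(OC)cc1)[C@](C)(O[Si](CC)(CC)CC)[C@@H](O[Si](CC)(CC)CC)CCS(=O)(=NC)c1ccccc1
F6 | step 12 | C8 Weinreb amide | C=C(C)[C@H]([C@@H](O)[C@H](O[Si](C)(C)C(C)(C)C)C(=O)N(C)OC)C[C@@H](OCc1ccc(OC)cc1)[C@](C)(O[Si](CC)(CC)CC)[C@@H](O[Si](CC)(CC)CC)CCS(=O)(=NC)c1ccccc1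
F7 | step 17 | C5,C9-bis{2-[bis(2,2,2-trifluoroethoxy)phosphoryl]propanoate} of 23 | C=C(C)[C@H]1C[C@@H](OCc3ccc(OC)cc3)[C@](C)(O)[C@@H](OC(=O)C(C)P(=O)(OCC(F)(F)F)OCC(F)(F)F)C[C@@H]2O[C@]2(C)[C@@H](OC(=O)C(C)P(=O)(OCC(F)(F)F)OCC(F)(F)F)[C@@H]1OC(=O)[C@H](C)CC
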